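**Plan**

- Numbering of the target: ring C1 (C=O), C2=C3, C4 (CH–OAc), C5 (C–OH); side-chain carbinol C1′.
- Retrosynthesis cuts, in order: the O1′ silyl ether, C2=C3 (ring-closing metathesis), the O4 acetyl, C1–C2 (vinyl Grignard) and C3=CH2 (Wittig), and last C5–C1′ (aldol).
- Forward: the chain is joined at C5–C1′ first, C3 and C1 are turned into a vinyl group and a vinyl ketone, the 4,5-acetonide is exchanged for the C4 acetate, and the only ring, the cyclopentenone, is closed at the end.
- Enabling feature: C4 and C5 are trans-dioxygenated ring carbons flanked by C3 and C1, so C1–C5–C4–C3 with its two oxygens is a 2-C-substituted (S,S)-tartrate. Only C2 and the C2=C3 bond are missing, and a diene with a vinyl group on C4 and an acryloyl group on C5 closes exactly there.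
- Stereochemistry: C4 and C5 come from dimethyl D-tartrate (C5 substituted with retention on the acetonide enolate), C1′ from the aldol transition state; the metathesis creates no stereocentre.

Key step: step 12

Assumption: the lithium enolate of the tartrate acetonide is taken to react on the face cis to the neighbouring ester group (net retention at C5), as is established for alkylations of this enolate.

**Step 1**
Reactants: 1 dimethyl D-tartrate
Product: 2 dimethyl (4S,5S)-2,2-dimethyl-1,3-dioxolane-4,5-dicarboxylate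
Conditions: Me2C(OMe)2, TsOH·H2O (cat.), cyclohexane, reflux, MeOH removed as azeotrope
Reagents that add atoms: 2,2-dimethoxypropane, COC(C)(C)OC
Why: Acid-catalysed transacetalisation (acetonide formation) of the threo diol is driven by removal of methanol and leaves both stereocentres untouched.

**Step 2**
Reactants: 2 dimethyl (4S,5S)-2,2-dimethyl-1,3-dioxolane-4,5-dicarboxylate; 3 tridecanal
Product: 5 dimethyl (4S,5S)-4-[(1S)-1-hydroxytridecyl]-2,2-dimethyl-1,3-dioxolane-4,5-dicarboxylate, via lithium enolate 4 (not isolated)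
Conditions: LiN(i-Pr)2 (1.05 equiv), THF, −78 °C, 15 min; then 3, −78 °C; AcOH quench at −78 °C
Reagents that add atoms: none
Why: Lithium ester-enolate aldol addition in which the trigonal C5 of 4 should be attacked on the face cis to the neighbouring CO2Me of the untouched dioxolane stereocentre (net retention; the ring C–O bond lies in the nodal plane of the enolate, so β-elimination is slow at −78 °C), while a closed six-membered lithium transition state with O–Li cis to the ring oxygen and the dodecyl chain equatorial should place the new hydroxyl syn to O5, i.e. 1′S.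

**Step 3**
Reactants: 5 hydroxy diester
Product: 6 dimethyl (4R,5S)-4-[(1S)-1-(tert-butyldimethylsilyloxy)tridecyl]-2,2-dimethyl-1,3-dioxolane-4,5-dicarboxylate
Conditions: TBSOTf (1.5 equiv), 2,6-lutidine, CH2Cl2, −78 → 0 °C
Reagents that add atoms: tert-butyldimethylsilyl trifluoromethanesulfonate, CC(C)(C)[Si](C)(C)OS(=O)(=O)C(F)(F)F
Why: Silyl triflate silylation of the hindered secondary alcohol with a non-nucleophilic amine base avoids the alkoxide, so neither retro-aldol cleavage nor lactonisation onto the cis ester should intervene.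

**Step 4**
Reactants: 6 silyl ether diester
Product: 7 methyl (4R,5S)-4-[(1S)-1-(tert-butyldimethylsilyloxy)tridecyl]-5-formyl-2,2-dimethyl-1,3-dioxolane-4-carboxylate
Conditions: i-Bu2AlH (1.1 equiv), CH2Cl2, −78 °C; aqueous potassium sodium tartrate; crude aldehyde kept cold and used at once
Reagents that add atoms: none
Why: Partial ester reduction with i-Bu2AlH, whose α-oxygen-chelated aluminium hemiacetal survives at −78 °C and releases the aldehyde only on work-up; the ester on the tertiary ring carbon should react well before the neopentyl-type ester on the fully substituted carbon next to the silyloxy group.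

**Step 5**
Reactants: 7 aldehyde
Product: 8 methyl (4R,5R)-4-[(1S)-1-(tert-butyldimethylsilyloxy)tridecyl]-5-ethenyl-2,2-dimethyl-1,3-dioxolane-4-carboxylate
Conditions: Ph3PCH3Br, KN(SiMe3)2, THF, 0 °C; then 7, −78 → 0 °C
Reagents that add atoms: methyltriphenylphosphonium bromide, C[P+](c1ccccc1)(c1ccccc1)c1ccccc1.[Br-]
Why: Wittig methylenation with the ylide made from KN(SiMe3)2 and added to at low temperature, the usual way to methylenate a configurationally labile α-alkoxy aldehyde without epimerising its α-carbon (C4 of the target); the hindered ester is inert.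

**Step 6**
Reactants: 8 vinyl ester
Product: 9 {(4R,5R)-4-[(1S)-1-(tert-butyldimethylsilyloxy)tridecyl]-5-ethenyl-2,2-dimethyl-1,3-dioxolan-4-yl}methanol
Conditions: i-Bu2AlH (3 equiv), CH2Cl2, −78 → 0 °C; aqueous potassium sodium tartrate
Reagents that add atoms: none
Why: Exhaustive hydride reduction of the remaining hindered ester to the primary alcohol; the weakly basic aluminium alkoxide should not provoke silyl migration, and alkene, acetonide and silyl ether are inert.

**Step 7**
Reactants: 9 primary alcohol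
Product: 10 (4R,5R)-4-[(1S)-1-(tert-butyldimethylsilyloxy)tridecyl]-5-ethenyl-2,2-dimethyl-1,3-dioxolane-4-carbaldehyde
Conditions: Dess–Martin periodinane, CH2Cl2, 0 °C → rt
Reagents that add atoms: none
Why: Dess–Martin oxidation of a neopentyl-type primary alcohol gives an aldehyde with no α-hydrogen, which cannot epimerise.

**Step 8**
Reactants: 10 aldehyde; 11 vinylmagnesium bromide
Product: 12 1-{(4R,5R)-4-[(1S)-1-(tert-butyldimethylsilyloxy)tridecyl]-5-ethenyl-2,2-dimethyl-1,3-dioxolan-4-yl}prop-2-en-1-ol (both carbinol epimers)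
Conditions: CH2=CHMgBr (1.5 equiv), THF, −78 → −40 °C; aqueous NH4Cl
Reagents that add atoms: none
Why: Grignard 1,2-addition to a non-enolisable aldehyde; the new carbinol centre needs no control because step 9 removes it.

**Step 9**
Reactants: 12 allylic alcohol
Product: 13 1-{(4R,5R)-4-[(1S)-1-(tert-butyldimethylsilyloxy)tridecyl]-5-ethenyl-2,2-dimethyl-1,3-dioxolan-4-yl}prop-2-en-1-one
Conditions: Dess–Martin periodinane, CH2Cl2, 0 °C → rt; used without storage
Reagents that add atoms: none
Why: Dess–Martin oxidation of the secondary allylic alcohol converges both epimers on the vinyl ketone under near-neutral conditions that spare acetonide and silyl ether.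

**Step 10**
Reactants: 13 dienone acetonide
Product: 14 (4R,5R)-4-[(1S)-1-(tert-butyldimethylsilyloxy)tridecyl]-4,5-dihydroxyhepta-1,6-dien-3-one
Conditions: TFA–H2O (9:1), CH2Cl2, 0 °C, short reaction time; NaHCO3 work-up
Reagents that add atoms: none
Why: Acid-catalysed acetal hydrolysis frees the 4,5-diol, which must happen before cyclisation because these two oxygens end up trans on the five-membered ring; the hindered secondary silyl ether should cleave far more slowly than the acetonide under brief cold aqueous acid.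

**Step 11**
Reactants: 14 diol dienone
Product: 15 (3R,4R)-4-[(1S)-1-(tert-butyldimethylsilyloxy)tridecyl]-4-hydroxy-5-oxohepta-1,6-dien-3-yl acetate
Conditions: Ac2O (1.3 equiv), pyridine, DMAP (5 mol%), CH2Cl2, 0 °C
Reagents that add atoms: acetic anhydride, CC(=O)OC(C)=O
Why: Nucleophile-catalysed acylation distinguishes the secondary allylic C4 hydroxyl from the tertiary C5 hydroxyl on steric grounds while O1′ is blocked as its silyl ether.

**Step 12**
Reactants: 15 acetoxy dienone
Product: 16 (1R,5R)-5-[(1S)-1-(tert-butyldimethylsilyloxy)tridecyl]-5-hydroxy-4-oxocyclopent-2-en-1-yl acetate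
Conditions: (H2IMes)(PCy3)Cl2Ru=CHPh (second-generation Grubbs catalyst, 5–10 mol%), 1,4-benzoquinone (10 mol%), CH2Cl2 (0.005 M), 40 °C
Reagents that add atoms: none
Why: The ruthenium benzylidene should first exchange with the more electron-rich vinyl group on C4, and the resulting alkylidene then adds across the electron-poor acryloyl alkene by [2+2] cycloaddition; cycloreversion of the ruthenacyclobutane forms C2=C3 and releases ethylene. The closest known reaction type is ring-closing metathesis of 1,6-dien-3-ones to 4-oxygenated cyclopent-2-enones. The one ring formed, the cyclopentenone C1–C5, is closed by intramolecular olefin metathesis between two terminal alkenes on the adjacent carbons C4 and C5. No stereocentre is formed and none can epimerise, since C5 is fully substituted and the neutral conditions leave C4–H alone. The step needs cyclisation over cross-metathesis oligomers and no ruthenium-hydride alkene migration; the fully substituted C5 (gem-disubstituent effect), high dilution and benzoquinone should provide this.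

**Step 13**
Reactants: 16 silyl ether of the target
Product: 17 (1R,5S)-5-hydroxy-5-[(1S)-1-hydroxytridecyl]-4-oxocyclopent-2-en-1-yl acetate (target)
Conditions: aqueous HF (48%), MeCN, 0 °C → rt; NaHCO3 work-up
Reagents that add atoms: none
Why: Acidic fluoride desilylation (Si–F bond formation) removes the silyl ether without base, so the acetate should neither migrate nor should the enone γ-position be deprotonated; no stereocentre changes.

**Compound list**

1 | dimethyl D-tartrate, dimethyl (2S,3S)-2,3-dihydroxybutanedioate | COC(=O)[C@@H](O)[C@H](O)C(=O)OC | starting material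
2 | dimethyl (4S,5S)-2,2-dimethyl-1,3-dioxolane-4,5-dicarboxylate | COC(=O)[C@H]1OC(C)(C)O[C@@H]1C(=O)OC | intermediate
3 | tridecanal | CCCCCCCCCCCCC=O | starting material
4 | lithium enolate of 2, methyl (5S)-4-[(lithiooxy)(methoxy)methylidene]-2,2-dimethyl-1,3-dioxolane-5-carboxylate, O–Li cis to the ring oxygen | COC(=O)[C@H]1OC(C)(C)O/C1=C(/OC)O[Li] | intermediate
5 | dimethyl (4S,5S)-4-[(1S)-1-hydroxytridecyl]-2,2-dimethyl-1,3-dioxolane-4,5-dicarboxylate | CCCCCCCCCCCC[C@H](O)[C@]1(C(=O)OC)OC(C)(C)O[C@@H]1C(=O)OC | intermediate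
6 | dimethyl (4R,5S)-4-[(1S)-1-(tert-butyldimethylsilyloxy)tridecyl]-2,2-dimethyl-1,3-dioxolane-4,5-dicarboxylate | CCCCCCCCCCCC[C@H](O[Si](C)(C)C(C)(C)C)[C@]1(C(=O)OC)OC(C)(C)O[C@@H]1C(=O)OC | intermediate
7 | methyl (4R,5S)-4-[(1S)-1-(tert-butyldimethylsilyloxy)tridecyl]-5-formyl-2,2-dimethyl-1,3-dioxolane-4-carboxylate | CCCCCCCCCCCC[C@H](O[Si](C)(C)C(C)(C)C)[C@]1(C(=O)OC)OC(C)(C)O[C@@H]1C=O | intermediate
8 | methyl (4R,5R)-4-[(1S)-1-(tert-butyldimethylsilyloxy)tridecyl]-5-ethenyl-2,2-dimethyl-1,3-dioxolane-4-carboxylate | CCCCCCCCCCCC[C@H](O[Si](C)(C)C(C)(C)C)[C@]1(C(=O)OC)OC(C)(C)O[C@@H]1C=C | intermediate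
9 | {(4R,5R)-4-[(1S)-1-(tert-butyldimethylsilyloxy)tridecyl]-5-ethenyl-2,2-dimethyl-1,3-dioxolan-4-yl}methanol | CCCCCCCCCCCC[C@H](O[Si](C)(C)C(C)(C)C)[C@]1(CO)OC(C)(C)O[C@@H]1C=C | intermediate
10 | (4R,5R)-4-[(1S)-1-(tert-butyldimethylsilyloxy)tridecyl]-5-ethenyl-2,2-dimethyl-1,3-dioxolane-4-carbaldehyde | CCCCCCCCCCCC[C@H](O[Si](C)(C)C(C)(C)C)[C@]1(C=O)OC(C)(C)O[C@@H]1C=C | intermediate
11 | vinylmagnesium bromide | C=C[Mg]Br | starting material
12 | 1-{(4R,5R)-4-[(1S)-1-(tert-butyldimethylsilyloxy)tridecyl]-5-ethenyl-2,2-dimethyl-1,3-dioxolan-4-yl}prop-2-en-1-ol, both carbinol epimers | CCCCCCCCCCCC[C@H](O[Si](C)(C)C(C)(C)C)[C@]1(C(O)C=C)OC(C)(C)O[C@@H]1C=C | intermediate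
13 | 1-{(4R,5R)-4-[(1S)-1-(tert-butyldimethylsilyloxy)tridecyl]-5-ethenyl-2,2-dimethyl-1,3-dioxolan-4-yl}prop-2-en-1-one | CCCCCCCCCCCC[C@H](O[Si](C)(C)C(C)(C)C)[C@]1(C(=O)C=C)OC(C)(C)O[C@@H]1C=C | intermediate
14 | (4R,5R)-4-[(1S)-1-(tert-butyldimethylsilyloxy)tridecyl]-4,5-dihydroxyhepta-1,6-dien-3-one | CCCCCCCCCCCC[C@H](O[Si](C)(C)C(C)(C)C)[C@@](O)(C(=O)C=C)[C@H](O)C=C | intermediate
15 | (3R,4R)-4-[(1S)-1-(tert-butyldimethylsilyloxy)tridecyl]-4-hydroxy-5-oxohepta-1,6-dien-3-yl acetate | CCCCCCCCCCCC[C@H](O[Si](C)(C)C(C)(C)C)[C@@](O)(C(=O)C=C)[C@H](OC(C)=O)C=C | intermediate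
16 | (1R,5R)-5-[(1S)-1-(tert-butyldimethylsilyloxy)tridecyl]-5-hydroxy-4-oxocyclopent-2-en-1-yl acetate | CCCCCCCCCCCC[C@H](O[Si](C)(C)C(C)(C)C)[C@@]1(O)C(=O)C=C[C@H]1OC(C)=O | intermediate
17 | (1R,5S)-5-hydroxy-5-[(1S)-1-hydroxytridecyl]-4-oxocyclopent-2-en-1-yl acetate | CCCCCCCCCCCC[C@H](O)[C@@]1(O)C(=O)C=C[C@H]1OC(C)=O | target

**Step count and risks**

Total: 13 steps. Longest linear sequence: 13 steps, from 1 to 17.

Steps most likely to fail:

1. Step 2. The aldol may show poor facial selectivity at the aldehyde carbon, so that C1′ is formed as a mixture or with the opposite sense; the enolate may also partly decompose by β-elimination before it is trapped. The fallback sets out from 2 and comes back at 5, and it replaces substrate control at C1′ by reagent control. The aldol is run as before, and 5 is taken on together with its C1′ epimer, dimethyl (4S,5S)-4-[(1R)-1-hydroxytridecyl]-2,2-dimethyl-1,3-dioxolane-4,5-dicarboxylate F1, without separation. Dess–Martin oxidation (CH2Cl2, rt) should give the β-keto diester dimethyl (4R,5S)-2,2-dimethyl-4-tridecanoyl-1,3-dioxolane-4,5-dicarboxylate F2. Corey–Bakshi–Shibata reduction of F2 with (R)-2-methyl-CBS-oxazaborolidine and BH3·SMe2 (toluene, −40 °C) should return 5; the fully substituted dioxolane carbon acts as the large group and the unbranched chain as the small one, which with the (R)-catalyst corresponds to 1′S.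

2. Step 10. With the acid present, the freed C4 hydroxyl or water may add to the vinyl ketone, the dienone may oligomerise, or the silyl ether may be lost together with the acetonide. The fallback sets out from 12 and comes back at 15; it removes the acetonide before the vinyl ketone exists. Alcohol 12 is converted with 4-methoxybenzyl 2,2,2-trichloroacetimidate and La(OTf)3 (cat., toluene, rt) into the 4-methoxybenzyl ether of 12 at the allylic carbinol F3. Hydrolysis with 80% aqueous AcOH at 50 °C should give the 4,5-diol 4-methoxybenzyl ether F4. Acetylation (Ac2O, pyridine, DMAP, 0 °C) at the secondary C4 hydroxyl gives the C4 acetate 4-methoxybenzyl ether F5. DDQ in wet CH2Cl2 then frees the allylic alcohol acetate F6, and Dess–Martin oxidation of F6 gives 15.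

3. Step 4. Discrimination between the two methyl esters may be incomplete, giving over-reduction or reduction at the ester on the quaternary carbon. The fallback sets out from 5 and comes back at 7; it differentiates the esters by functional group instead of by hindrance. Heating 5 with camphorsulfonic acid (cat.) in toluene should close the C1′ hydroxyl onto the only ester that is cis to it, giving the cis-fused bicyclic lactone methyl (3aS,4S,6aS)-4-dodecyl-2,2-dimethyl-6-oxotetrahydrofuro[3,4-d][1,3]dioxole-3a-carboxylate F7. Aminolysis of the lactone with MeNH(OMe)·HCl and AlMe3 (CH2Cl2, 0 °C) gives the hydroxy N-methoxy-N-methylamide methyl (4S,5S)-4-[(1S)-1-hydroxytridecyl]-5-[methoxy(methyl)carbamoyl]-2,2-dimethyl-1,3-dioxolane-4-carboxylate F8. Silylation (TBSOTf, 2,6-lutidine) gives its silyl ether methyl (4R,5S)-4-[(1S)-1-(tert-butyldimethylsilyloxy)tridecyl]-5-[methoxy(methyl)carbamoyl]-2,2-dimethyl-1,3-dioxolane-4-carboxylate F9. Reduction of the amide with i-Bu2AlH (THF, −78 °C), which stops at the chelated hemiaminal and leaves the hindered ester alone, gives 7.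

**Further compounds**

F1 | step 2 | dimethyl (4S,5S)-4-[(1R)-1-hydroxytridecyl]-2,2-dimethyl-1,3-dioxolane-4,5-dicarboxylate | CCCCCCCCCCCC[C@@H](O)[C@]1(C(=O)OC)OC(C)(C)O[C@@H]1C(=O)OC
F2 | step 2 | dimethyl (4R,5S)-2,2-dimethyl-4-tridecanoyl-1,3-dioxolane-4,5-dicarboxylate | CCCCCCCCCCCCC(=O)[C@]1(C(=O)OC)OC(C)(C)O[C@@H]1C(=O)OC
F3 | step 10 | 4-methoxybenzyl ether of 12 at the allylic carbinol, ring and side-chain configuration as in 12 | CCCCCCCCCCCC[C@H](O[Si](C)(C)C(C)(C)C)[C@]1(C(OCc2ccc(OC)cc2)C=C)OC(C)(C)O[C@@H]1C=C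
F4 | step 10 | 4-[(1S)-1-(tert-butyldimethylsilyloxy)tridecyl]-3-(4-methoxybenzyloxy)hepta-1,6-diene-4,5-diol, configuration at C4, C5 and C1′ as in 14 | CCCCCCCCCCCC[C@H](O[Si](C)(C)C(C)(C)C)[C@@](O)(C(OCc1ccc(OC)cc1)C=C)[C@H](O)C=C
F5 | step 10 | 4-[(1S)-1-(tert-butyldimethylsilyloxy)tridecyl]-4-hydroxy-5-(4-methoxybenzyloxy)hepta-1,6-dien-3-yl acetate, configuration as in 15 | CCCCCCCCCCCC[C@H](O[Si](C)(C)C(C)(C)C)[C@@](O)(C(OCc1ccc(OC)cc1)C=C)[C@H](OC(C)=O)C=C
F6 | step 10 | 4-[(1S)-1-(tert-butyldimethylsilyloxy)tridecyl]-4,5-dihydroxyhepta-1,6-dien-3-yl acetate, configuration as in 15 | CCCCCCCCCCCC[C@H](O[Si](C)(C)C(C)(C)C)[C@@](O)(C(O)C=C)[C@H](OC(C)=O)C=C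
F7 | step 4 | methyl (3aS,4S,6aS)-4-dodecyl-2,2-dimethyl-6-oxotetrahydrofuro[3,4-d][1,3]dioxole-3a-carboxylate | CCCCCCCCCCCC[C@@H]1OC(=O)[C@H]2OC(C)(C)O[C@@]12C(=O)OC
F8 | step 4 | methyl (4S,5S)-4-[(1S)-1-hydroxytridecyl]-5-[methoxy(methyl)carbamoyl]-2,2-dimethyl-1,3-dioxolane-4-carboxylate | CCCCCCCCCCCC[C@H](O)[C@]1(C(=O)OC)OC(C)(C)O[C@@H]1C(=O)N(C)OC
F9 | step 4 | methyl (4R,5S)-4-[(1S)-1-(tert-butyldimethylsilyloxy)tridecyl]-5-[methoxy(methyl)carbamoyl]-2,2-dimethyl-1,3-dioxolane-4-carboxylate | CCCCCCCCCCCC[C@H](O[Si](C)(C)C(C)(C)C)[C@]1(C(=O)OC)OC(C)(C)O[C@@H]1C(=O)N(C)OC
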